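Early in each earlier run G climbs fast and later bends, and that bend can be read.

| flask | J | Z | temperature | remark | time |
|---|---|---|---|---|---|
| red | 0.20 M | 0.22 M | 65 °C | run made earlier |  |
| amber | 0.20 M | 0.29 M | 76 °C | run made earlier |  |
| blue | 0.20 M | 0.45 M | 65 °C | run made earlier |  |
| eta | 0.20 M | 0.260 M |  | at 60 °C until 40 h, from then on at 80 °C | 5.0 d |
| delta | 0.20 M | 0.400 M |  | at 80 °C throughout | 5.0 d |

red run (percent of the J charged)

| time / d | G / % |
|---|---|
| 0.833 | 33 |
| 1.67 | 52 |
| 2.50 | 68 |
| 4.00 | 81 |

amber run (percent of the J charged)

| time / h | G / % |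
|---|---|
| 5.00 | 29 |
| 15.0 | 62 |
| 25.0 | 75 |
| 40.0 | 84 |

blue run (percent of the J charged)

| time / d | G / % |
|---|---|
| 0.417 | 20 |
| 1.25 | 45 |
| 2.50 | 68 |
| 4.00 | 81 |

(each reading ± 2 percentage points)

- the winner by amount of G, in percent of the J charged; "neither" if no more than 2 percentage points parts them (eta / delta / neither)
- how much G is there at the end, in percent of the J charged: eta
- how much G is there at the end, in percent of the J charged: delta

- the numbers in the tables scatter by 2 percentage points (one standard deviation)
- steps thought possible: Z + L -> E; J -> L; Z + E -> D; J -> G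

Two chemists argue over eta and delta. Both see that red and blue read 68% and 68% of G at 2.50 d, although blue holds twice the Z of red, so neither looks to Z for the G seen so far.

The first chemist counts half-lives, starting from amber. Taking its last reading, 84%, as a first plateau, the reading at 15.0 h gives a first-order rate of 0.0893 h⁻¹. At that rate amber was still short of its plateau at 40.0 h, so the plateau goes up to 86.4%. Put back in, this gives a rate of 0.0842 h⁻¹ and a plateau of 87.0%. That figure, read off readings with their scatter, is the plateau share, the percent of the J used up that ends as G (the selectivity), so G is the plateau share times the part of J used.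

Read this way, J in amber has a half-life of 8.23 h. Eta's stretch at 80 °C, hotter than amber, lasts 80.0 h, which is 9.72 such half-lives; even at amber's rate, the first chemist reckons, that leaves 0.119% of the J present at the change. Delta has longer at that temperature, so by this reckoning both flasks end at the plateau share.

The second chemist counts hot hours. Eta sits at 60 °C for 40 h and so gets 66.7% of delta's time at 80 °C, so this chemist expects eta to trail delta.

The forecast sides with the first: 87.5% for eta (83% to 92%), 86% for delta (81% to 90%), verdict neither, since both “finish with J exhausted, and the G yield is just the selectivity”. The reckoning above gives one figure for both, 87.0%, where the forecast has two.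

The simulation gives G 89.0% in eta and 89.3% in delta at 5.0 d, 0.30 percentage points apart, so the verdict is neither.

    Z + L → E (k = 4.20 × 10⁻⁴ L mol⁻¹ min⁻¹, Ea = 84.0 kJ mol⁻¹)
    J → L (k = 2.30 × 10⁻⁵ min⁻¹, Ea = 112 kJ mol⁻¹)
    Z + E → D (k = 6.00 × 10⁻⁴ L mol⁻¹ min⁻¹, Ea = 100 kJ mol⁻¹)
    J → G (k = 1.80 × 10⁻⁴ min⁻¹, Ea = 115 kJ mol⁻¹)
    (constants at 60 °C)

At the change, 1.67 d, eta held J 61.4% and G 34.2%; at 5.00 d it held J 0% and G 89.0%. The hot-hours view has its ground in a flask that ends with J unused, such as the neighbour flask, delta kept at 55 °C, which holds J 45.9% at 5.00 d. The plateau share times the J used gives 47.1% of G there, and that flask holds 47.8%.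

Readings and results were computed with constants of no real substance; the scatter is artificial.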